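0.714: that is the free catalyst of this flask as a fraction of its impurity charge. So this flask holds less free catalyst than impurity, and if all its catalyst ends as spent catalyst, you expect the impurity to keep 28.6% of its charge.

| flask | substrate | free catalyst | impurity | remark | time |
|---|---|---|---|---|---|
| west | 0.13 mM | 0.5 mol% | 1.4 µM | run made earlier |  |
| south-east | 0.30 mM | 0.5 mol% | 1.4 µM | run made earlier |  |
| south | 0.20 mM | 0.25 mol% | 1.4 µM | run made earlier |  |
| flask | 0.20 mM | 0.5 mol% | 1.4 µM |  | 4.0 min |

| run | time / min | target / % | isomer of the product / % | substrate / % |
|---|---|---|---|---|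
| west | 0.333 | 1.1 | 3.0 | 95.8 |
| west | 0.667 | 2.4 | 3.0 | 94.0 |
| west | 1.50 | 3.7 | 3.6 | 95.3 |
| west | 4.00 | 2.3 | 2.1 | 93.6 |
| south-east | 0.500 | 12.4 | 13.2 | 74.3 |
| south-east | 1.33 | 20.6 | 19.7 | 62.2 |
| south-east | 2.50 | 26.2 | 28.7 | 44.1 |
| south-east | 4.00 | 34.6 | 37.5 | 24.5 |
| south | 0.500 | 0.5 | 3.0 | 96.1 |
| south | 1.33 | 4.7 | 1.2 | 95.5 |
| south | 2.50 | 1.6 | 2.2 | 95.6 |
| south | 4.00 | 3.6 | 2.0 | 95.3 |

(readings scatter by 1 percentage point)

- candidate steps: substrate + free catalyst -> catalyst intermediate A; catalyst intermediate B -> free catalyst + target; catalyst intermediate A -> catalyst intermediate B; free catalyst + impurity -> spent catalyst; target <-> isomer of the product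

* amount of target at 4.0 min, in percent of the substrate charged
* amount of isomer of the product at 4.0 min, in percent of the substrate charged

West and south also hold less catalyst than impurity, and their substrate readings lie flat. South-east, with catalyst above impurity, runs on, so I leave it out of this reckoning. But in the candidate steps substrate and impurity each react with free catalyst, first order in it, so if those steps hold, the logarithms of the fractions left of each keep a constant ratio as free catalyst moves.

Averaging the four readings, west keeps 94.7% of its substrate and south 95.6%, while their impurity should stand at 53.6% and 64.3%. Pooled, those readings give 0.0933, the competition ratio, the logarithm of the substrate fraction left over that of the impurity fraction left.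

So I reckon this flask keeps 89.0% of its substrate. Split as in the last south-east reading, the 11.0% converted is 5.29% target and 5.74% isomer of the product.

The forecast, for which the impurity “acts as a titrant for the catalyst”, says 5.5% of target (3.8% to 8%) and 5.8% of isomer (4% to 8.3%), both slightly above mine.

The flask gives 5.15% of target and 5.66% of isomer of the product, with 28.6% of its impurity and 89.2% of its substrate left.

    substrate + free catalyst → catalyst intermediate A (k = 2.10 × 10⁵ /M/s)
    catalyst intermediate B → free catalyst + target (k = 11.0 /s)
    catalyst intermediate A → catalyst intermediate B (k = 34.0 /s)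
    free catalyst + impurity → spent catalyst (k = 2.30 × 10⁶ /M/s)
    target ⇌ isomer of the product (K = 1.10, k = 0.200 /s)

Now take the neighbour flask with 0.12 mol% of free catalyst, its other charges unchanged. Its catalyst is 0.171 of its impurity, so you expect 82.9% of the impurity to stay, and the same ratio then keeps 98.3% of the substrate, 1.70% converted. That neighbour flask ends with 83% of its impurity, 98% of its substrate, 0.811% of target and 0.892% of isomer of the product.

The earlier runs and the new flask were generated by integration with made-up constants, and the scatter is random.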